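The ring is numbered C1 (C=O), C2=C3, C4 (CHOH), C5 (C(OH) bearing the chain) and C6 (CH2). The oxygens on C1 and C4 stand 1,4 to each other across the C2=C3 alkene of the cyclohexenone ring, which is the pattern left by an opened 2,3-dioxabicyclo[2.2.2]oct-5-ene.
Retrosynthesis: the two oxygens are re-joined (O–O), then C1–O and C4–O are cut together ([4+2] with singlet oxygen) to reach an (S)-cyclohexa-2,4-dien-1-ol. Next C5–C1' (ring to chain) and C11'–C12' (inside the chain) are cut.
Forward: the C6 and C11 pieces are joined to the C17 chain and its Grignard reagent is added to benzoquinone monoketal, so the carbocycle is bought. One ring alkene is then reduced, the carbonyl is erased by a Shapiro reaction, and the dioxabicycle is closed and opened again.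
Stereochemistry: C5 comes from a ligand-controlled copper hydride desymmetrisation of the achiral p-quinol ether. C4 is relayed from C5 through the face of the cycloaddition. The E alkene is bought with (E)-hex-3-en-1-ol.

Key step: step 9

The ligand of step 6 is used as the enantiomer that leaves the (S)-enone. The sense of induction has to be checked on the hydroxy enone of that step, and both enantiomers of the ligand are equally available.

Step 1
Reactants: 1 (E)-hex-3-en-1-ol
Product: 2 (E)-1-bromohex-3-ene
Conditions: CBr4, PPh3, CH2Cl2, 0 °C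
Reagents that add atoms: tetrabromomethane, BrC(Br)(Br)Br
Why: Appel reaction, in which bromide displaces the alkoxyphosphonium ion of the primary alcohol in an SN2 step under neutral conditions that leave the E alkene untouched.

Step 2
Reactants: 2 (E)-1-bromohex-3-ene; 3 11-bromoundecan-1-ol
Product: 6 (E)-heptadec-14-en-1-ol, via hexenylmagnesium bromide 4 (not isolated), via bromomagnesium bromoundecanolate 5 (not isolated)
Conditions: Mg, THF, rt (2 to 4, 2.3 equiv.); 3, Li2CuCl4 (3 mol%), NMP, THF, −10 °C to rt; aq. work-up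
Reagents that add atoms: magnesium, [Mg] (kept only in 4 and 5)
Why: Copper-catalysed cross-coupling of a primary Grignard reagent with a primary alkyl bromide forms C11'–C12', the first equivalent of 4 only turns the hydroxyl into the inert alkoxide 5, and the homoallylic Grignard reagent keeps its E geometry at or below room temperature.

Step 3
Reactants: 6 (E)-heptadec-14-en-1-ol
Product: 7 (E)-17-bromoheptadec-3-ene
Conditions: CBr4, PPh3, CH2Cl2, 0 °C
Reagents that add atoms: tetrabromomethane, BrC(Br)(Br)Br
Why: A second Appel reaction on an unhindered primary alcohol, again neutral and without effect on the remote alkene.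

Step 4
Reactants: 7 (E)-17-bromoheptadec-3-ene; 8 4,4-dimethoxycyclohexa-2,5-dien-1-one
Product: 11 4-[(E)-heptadec-14-enyl]-4-hydroxycyclohexa-2,5-dien-1-one, via heptadecenylmagnesium bromide 9 (not isolated), via quinol dimethyl ketal 10 (not isolated)
Conditions: Mg, THF, 40 °C; 8, LaCl3·2LiCl (0.3 equiv.), THF, −78 to −20 °C; H2O; then (CO2H)2, THF/H2O, rt
Reagents that add atoms: magnesium, [Mg] (kept only in 9); water, O
Why: 1,2-Addition of a primary alkyl Grignard reagent to the carbonyl of a quinone monoketal, assisted by the oxophilic lanthanum salt, followed by mild acid hydrolysis of the labile bis-allylic ketal is the standard non-oxidative entry to 4-alkyl-p-quinols, and no stereocentre arises because 11 has a mirror plane.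

Step 5
Reactants: 11 4-[(E)-heptadec-14-enyl]-4-hydroxycyclohexa-2,5-dien-1-one
Product: 12 4-[(E)-heptadec-14-enyl]-4-(triethylsilyloxy)cyclohexa-2,5-dien-1-one
Conditions: Et3SiOTf, 2,6-lutidine, CH2Cl2, −78 to 0 °C
Reagents that add atoms: triethylsilyl trifluoromethanesulfonate, CC[Si](CC)(CC)OS(=O)(=O)C(F)(F)F
Why: Silyl triflate silylation of a tertiary alcohol, which keeps the hydroxyl out of the silane chemistry of the next step and makes the two groups on the prochiral carbon clearly different in size; the dienone has no enolisable hydrogen.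

Step 6
Reactants: 12 4-[(E)-heptadec-14-enyl]-4-(triethylsilyloxy)cyclohexa-2,5-dien-1-one
Product: 15 (4S)-4-[(E)-heptadec-14-enyl]-4-hydroxycyclohex-2-en-1-one, via bis-silyl dienol ether 13 (not isolated), via triethylsilyl enone 14 (not isolated)
Conditions: Cu(OAc)2 (5 mol%), 1,2-bis(trans-2,5-diphenylphospholan-1-yl)ethane (6 mol%, enantiomer appropriate to the required 4S configuration of 15), (EtO)2MeSiH (1.3 equiv.), toluene, −20 °C; then Bu4NF, THF, 0 °C to rt
Reagents that add atoms: diethoxy(methyl)silane, C[SiH](OCC)OCC (silicon kept only in 13)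
Why: Desymmetrising asymmetric conjugate reduction of a 4,4-disubstituted cyclohexa-2,5-dienone, in which the ligated copper hydride gives hydride to one of the two enantiotopic β-carbons and so makes the carbinol carbon (C5 of the target) the S stereocentre, the ring is parked as dienol silane 13 so that the second alkene is spared, the isolated chain alkene is inert, and fluoride then frees ketone and carbinol.

Step 7
Reactants: 15 (4S)-4-[(E)-heptadec-14-enyl]-4-hydroxycyclohex-2-en-1-one
Product: 16 N'-{(4S)-4-[(E)-heptadec-14-enyl]-4-hydroxycyclohex-2-en-1-ylidene}-4-methylbenzenesulfonohydrazide (C=N isomers)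
Conditions: TsNHNH2, MeOH, rt
Reagents that add atoms: 4-methylbenzenesulfonohydrazide, Cc1ccc(cc1)S(=O)(=O)NN
Why: Plain hydrazone condensation at the enone carbonyl, conjugate addition being held back by the fully substituted carbon next to the β-position, with no effect on the stereocentre.

Step 8
Reactants: 16 N'-{(4S)-4-[(E)-heptadec-14-enyl]-4-hydroxycyclohex-2-en-1-ylidene}-4-methylbenzenesulfonohydrazide
Product: 18 (1S)-1-[(E)-heptadec-14-enyl]cyclohexa-2,4-dien-1-ol, via dienyllithium alkoxide 17 (not isolated)
Conditions: MeLi (4 equiv.), Et2O/THF, −78 °C to rt; H2O, 0 °C; base-washed glassware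
Reagents that add atoms: methyllithium, [Li]C (lithium kept only in 17)
Why: Shapiro reaction of an enone tosylhydrazone, in which the only sp3 C–H next to the C=N bond (the γ-carbon carries none) is removed, sulfinate and nitrogen leave and the dienyllithium is protonated to the homoannular diene, while the carbinol travels as a lithium alkoxide that cannot act as a leaving group and the acid-labile arene hydrate meets only basic media.

Step 9
Reactants: 18 (1S)-1-[(E)-heptadec-14-enyl]cyclohexa-2,4-dien-1-ol
Product: 19 (1R,4R,7S)-7-[(E)-heptadec-14-enyl]-2,3-dioxabicyclo[2.2.2]oct-5-en-7-ol (peroxide bridge on the hydroxyl face)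
Conditions: O2, 5,10,15,20-tetraphenylporphyrin (1 mol%), white LED, K2CO3 (solid), toluene (dilute), −40 °C; kept cold on concentration
Reagents that add atoms: dioxygen, O=O
Why: Sensitised singlet oxygen adds to the s-cis C1=C2–C3=C4 diene of 18 in a concerted suprafacial [4+2] cycloaddition that forms the C1–O and C4–O bonds at once, and the closest known reaction type is the dye-sensitised photooxygenation of cyclohexa-1,3-dienes to 2,3-dioxabicyclo[2.2.2]oct-5-enes. The one new ring, the six-membered 1,2-dioxine C1–O–O–C4–C3=C2, closes by cycloaddition across the carbocycle, which thereby becomes a bridged bicycle. Both new stereocentres (C1 and C4) follow from the face attacked, and that face is set by C5: the pseudoaxial free hydroxyl can hydrogen-bond to the incoming, negatively polarised oxygen, as in the photooxygenation of chiral allylic alcohols in non-polar media, and it is smaller than the chain CH2 on the other face. For this reason the silyl group is taken off beforehand and a cold, dilute, non-coordinating solvent is used. Chemoselectivity against the chain alkene is secured by the much faster reaction of a cisoid ring diene compared with the slow ene reaction of an isolated 1,2-disubstituted alkene, so irradiation is stopped once 18 is consumed. The neutral medium over solid K2CO3 keeps the arene hydrate from losing water.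

Step 10
Reactants: 19 (1R,4R,7S)-7-[(E)-heptadec-14-enyl]-2,3-dioxabicyclo[2.2.2]oct-5-en-7-ol
Product: 20 (4R,5S)-5-[(E)-heptadec-14-enyl]-4,5-dihydroxycyclohex-2-en-1-one
Conditions: Et3N (0.3 equiv.), CH2Cl2, 0 °C
Reagents that add atoms: none
Why: Kornblum–DeLaMare fragmentation, in which the amine removes the bridgehead C1–H flanked only by the C6 methylene rather than the C4–H shielded by the fully substituted C5, the O–O bond breaks in an E2-like way to give the C1 ketone and a C4 alkoxide stabilised by the neighbouring C5 hydroxyl, C4 and C5 are untouched so the cis-diol is kept, and the weak base at 0 °C avoids β-elimination of the C5 hydroxyl.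

Compound list
1 | (E)-hex-3-en-1-ol | CC/C=C/CCO | starting material
2 | (E)-1-bromohex-3-ene | CC/C=C/CCBr | intermediate
3 | 11-bromoundecan-1-ol | OCCCCCCCCCCCBr | starting material
4 | (E)-hex-3-en-1-ylmagnesium bromide | CC/C=C/CC[Mg]Br | intermediate
5 | bromomagnesium 11-bromoundecan-1-olate | BrCCCCCCCCCCCO[Mg]Br | intermediate
6 | (E)-heptadec-14-en-1-ol | CC/C=C/CCCCCCCCCCCCCO | intermediate
7 | (E)-17-bromoheptadec-3-ene | CC/C=C/CCCCCCCCCCCCCBr | intermediate
8 | 4,4-dimethoxycyclohexa-2,5-dien-1-one | COC1(OC)C=CC(=O)C=C1 | starting material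
9 | (E)-heptadec-14-en-1-ylmagnesium bromide | CC/C=C/CCCCCCCCCCCCC[Mg]Br | intermediate
10 | 1-[(E)-heptadec-14-enyl]-4,4-dimethoxycyclohexa-2,5-dien-1-ol | CC/C=C/CCCCCCCCCCCCCC1(O)C=CC(OC)(OC)C=C1 | intermediate
11 | 4-[(E)-heptadec-14-enyl]-4-hydroxycyclohexa-2,5-dien-1-one | CC/C=C/CCCCCCCCCCCCCC1(O)C=CC(=O)C=C1 | intermediate
12 | 4-[(E)-heptadec-14-enyl]-4-(triethylsilyloxy)cyclohexa-2,5-dien-1-one | CC/C=C/CCCCCCCCCCCCCC1(O[Si](CC)(CC)CC)C=CC(=O)C=C1 | intermediate
13 | {[(4S)-4-[(E)-heptadec-14-enyl]-4-(triethylsilyloxy)cyclohexa-1,5-dien-1-yl]oxy}diethoxy(methyl)silane | CC/C=C/CCCCCCCCCCCCC[C@]1(O[Si](CC)(CC)CC)CC=C(O[Si](C)(OCC)OCC)C=C1 | intermediate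
14 | (4S)-4-[(E)-heptadec-14-enyl]-4-(triethylsilyloxy)cyclohex-2-en-1-one | CC/C=C/CCCCCCCCCCCCC[C@]1(O[Si](CC)(CC)CC)CCC(=O)C=C1 | intermediate
15 | (4S)-4-[(E)-heptadec-14-enyl]-4-hydroxycyclohex-2-en-1-one | CC/C=C/CCCCCCCCCCCCC[C@]1(O)CCC(=O)C=C1 | intermediate
16 | N'-{(4S)-4-[(E)-heptadec-14-enyl]-4-hydroxycyclohex-2-en-1-ylidene}-4-methylbenzenesulfonohydrazide (C=N isomers) | CC/C=C/CCCCCCCCCCCCC[C@]1(O)CCC(=NNS(=O)(=O)c2ccc(C)cc2)C=C1 | intermediate
17 | lithium (1S)-1-[(E)-heptadec-14-enyl]-4-lithiocyclohexa-2,4-dien-1-olate | CC/C=C/CCCCCCCCCCCCC[C@]1(O[Li])CC=C([Li])C=C1 | intermediate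
18 | (1S)-1-[(E)-heptadec-14-enyl]cyclohexa-2,4-dien-1-ol | CC/C=C/CCCCCCCCCCCCC[C@]1(O)CC=CC=C1 | intermediate
19 | (1R,4R,7S)-7-[(E)-heptadec-14-enyl]-2,3-dioxabicyclo[2.2.2]oct-5-en-7-ol | CC/C=C/CCCCCCCCCCCCC[C@]1(O)C[C@@H]2C=C[C@H]1OO2 | intermediate
20 | (4R,5S)-5-[(E)-heptadec-14-enyl]-4,5-dihydroxycyclohex-2-en-1-one | CC/C=C/CCCCCCCCCCCCC[C@]1(O)CC(=O)C=C[C@H]1O | target

Total step count: 10. Longest linear sequence: 10 steps (1 to 20); 3 and 8 are bought and enter this line directly.

Steps most likely to fail

Step 9. Facial selectivity may be poor, because repulsion between the hydroxyl lone pairs and the incoming oxygen can offset the hydrogen bond. The dienol may also lose water during irradiation.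
- The fallback sets out from 18 and fixes the face by coordination instead of by a hydrogen bond.
- VO(acac)2 and tert-butyl hydroperoxide in toluene at 0 °C epoxidise the allylic C3=C4 alkene from the hydroxyl face. This hydroxyl-directed epoxidation does not touch the chain alkene and gives (1R,2S,6R)-2-[(E)-heptadec-14-enyl]-7-oxabicyclo[4.1.0]hept-4-en-2-ol F1.
- Pd(PPh3)4 and acetic acid in THF open this vinyl epoxide through the π-allyl complex of divalent palladium. Overall retention and 1,4-regiochemistry lead to (1R,4R,5S)-5-[(E)-heptadec-14-enyl]-4,5-dihydroxycyclohex-2-en-1-yl acetate F2.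
- 2,2-Dimethoxypropane with pyridinium p-toluenesulfonate ties up the cis C4,C5-diol as (1R,4R,5S)-5-[(E)-heptadec-14-enyl]-4,5-(isopropylidenedioxy)cyclohex-2-en-1-yl acetate F3.
- K2CO3 in methanol frees (1R,4R,5S)-5-[(E)-heptadec-14-enyl]-4,5-(isopropylidenedioxy)cyclohex-2-en-1-ol F4.
- MnO2 in CH2Cl2 oxidises the only free allylic alcohol to (4R,5S)-5-[(E)-heptadec-14-enyl]-4,5-(isopropylidenedioxy)cyclohex-2-en-1-one F5.
- Aqueous acetic acid at room temperature removes the acetonide, and the route is rejoined at the target 20.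

Step 6. The catalyst may discriminate the two enantiotopic alkenes too weakly, since a silyloxy group and an unbranched alkyl group have to be told apart. Some double reduction may also occur.
- The fallback sets out from 12 and moves the desymmetrisation from a hydride transfer to a proton transfer.
- Exhaustive conjugate reduction with an achiral copper hydride (Cu(OAc)2, 1,2-bis(diphenylphosphino)benzene, excess (EtO)2MeSiH, t-BuOH, toluene) gives the achiral 4-[(E)-heptadec-14-enyl]-4-(triethylsilyloxy)cyclohexan-1-one F6.
- Enantioselective deprotonation follows with lithium bis[(S)-1-phenylethyl]amide in the presence of Me3SiCl at −100 °C. The antipode is chosen on the model of 4-tert-butylcyclohexanone, with the chain taking the equatorial place. The product is {[(4S)-4-[(E)-heptadec-14-enyl]-4-(triethylsilyloxy)cyclohex-1-en-1-yl]oxy}trimethylsilane F7.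
- Saegusa–Ito dehydrogenation with Pd(OAc)2 in MeCN comes back to the route at 14, which Bu4NF converts into 15 as in step 6.

Step 8. The trianion may be deprotonated incompletely at the α'-carbon, methyllithium may add to the C=N bond, or excess base may trigger loss of lithium oxide from the dienol alkoxide and aromatise the ring.
- The fallback sets out from 15 and replaces the strong-base route by a palladium-catalysed elimination.
- Luche reduction (NaBH4, CeCl3·7H2O, MeOH, 0 °C) gives (1S)-1-[(E)-heptadec-14-enyl]cyclohex-2-ene-1,4-diol F8 as a mixture of C4 epimers, which is of no consequence.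
- Ac2O and pyridine acylate only the secondary hydroxyl, giving (4S)-4-[(E)-heptadec-14-enyl]-4-hydroxycyclohex-2-en-1-yl acetate F9.
- Pd(PPh3)4 with Et3N in THF at 50 °C ionises the allylic acetate. The π-allyl intermediate loses the only available β-hydrogen, that of the ring CH2, because the other terminus adjoins the fully substituted carbinol carbon.
- The route is rejoined at 18 under basic conditions throughout.

Further compounds
F1 | step 9 | (1R,2S,6R)-2-[(E)-heptadec-14-enyl]-7-oxabicyclo[4.1.0]hept-4-en-2-ol | CC/C=C/CCCCCCCCCCCCC[C@]1(O)CC=C[C@H]2O[C@@H]12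
F2 | step 9 | (1R,4R,5S)-5-[(E)-heptadec-14-enyl]-4,5-dihydroxycyclohex-2-en-1-yl acetate | CC/C=C/CCCCCCCCCCCCC[C@]1(O)C[C@@H](OC(C)=O)C=C[C@H]1O
F3 | step 9 | (1R,4R,5S)-5-[(E)-heptadec-14-enyl]-4,5-(isopropylidenedioxy)cyclohex-2-en-1-yl acetate | CC/C=C/CCCCCCCCCCCCC[C@]12C[C@@H](OC(C)=O)C=C[C@H]1OC(C)(C)O2
F4 | step 9 | (1R,4R,5S)-5-[(E)-heptadec-14-enyl]-4,5-(isopropylidenedioxy)cyclohex-2-en-1-ol | CC/C=C/CCCCCCCCCCCCC[C@]12C[C@@H](O)C=C[C@H]1OC(C)(C)O2
F5 | step 9 | (4R,5S)-5-[(E)-heptadec-14-enyl]-4,5-(isopropylidenedioxy)cyclohex-2-en-1-one | CC/C=C/CCCCCCCCCCCCC[C@]12CC(=O)C=C[C@H]1OC(C)(C)O2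
F6 | step 6 | 4-[(E)-heptadec-14-enyl]-4-(triethylsilyloxy)cyclohexan-1-one | CC/C=C/CCCCCCCCCCCCCC1(O[Si](CC)(CC)CC)CCC(=O)CC1
F7 | step 6 | {[(4S)-4-[(E)-heptadec-14-enyl]-4-(triethylsilyloxy)cyclohex-1-en-1-yl]oxy}trimethylsilane | CC/C=C/CCCCCCCCCCCCC[C@]1(O[Si](CC)(CC)CC)CCC(O[Si](C)(C)C)=CC1
F8 | step 8 | (1S)-1-[(E)-heptadec-14-enyl]cyclohex-2-ene-1,4-diol (both C4 epimers) | CC/C=C/CCCCCCCCCCCCC[C@]1(O)CCC(O)C=C1
F9 | step 8 | (4S)-4-[(E)-heptadec-14-enyl]-4-hydroxycyclohex-2-en-1-yl acetate (both C1 epimers) | CC/C=C/CCCCCCCCCCCCC[C@]1(O)CCC(OC(C)=O)C=C1
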